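Watch E while the feed runs, and count J before charging.

| setting | noon | flask |
|---|---|---|
| Z | 20 mM (fed, over 15 h) | 20 mM (fed, over 15 h) |
| J | 1.2 equiv | 1.20 equiv |
| L | 0.11 mol% | 0.11 mol% |
| G | 1 mol% | 1 mol% |
| remark | the very flask that is asked about, followed so far; the fed solution adds 0.20 times the starting volume | the fed solution adds 0.20 times the starting volume |
| time |  | 15 d |

noon run (percent of the Z charged)

| time / d | E / % | D / % | Z / % |
|---|---|---|---|
| 0.167 | 9 | 5 | 18 |
| 0.333 | 12 | 14 | 27 |
| 0.833 | 10 | 74 | 11 |
| 1.67 | 2 | 97 | 0 |
| 4.00 | 1 | 97 | 0 |
| 8.00 | 0 | 100 | 0 |

(standard deviation of a reading: 2 percentage points)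

- charges are per starting volume, the dose included; the dosed solution carries all of it
- the numbers in the tables scatter by 2 percentage points (one standard deviation)
- percentages count the whole charge, also what has not yet gone in

- time up to 15 d at which E stands highest
- the amount of E, in percent of the Z charged, at that time

Where does E stand at the late end? In the noon run of this flask it reads 0% at 8.00 d, with D at 100%, so E does not stay behind there.

What pays for the step from E to D? J was not read, so I assume that each D costs one J. The quantity to carry is then the J margin, the equivalents of J charged less the one equivalent that full conversion of Z takes: 0.200 for this flask. My rule, for a flask in which Z is fully converted, is that a negative margin strands its size as E at the late end, and a positive one strands none.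

Does a positive margin say how high E climbs? No, it says nothing of the peak, so the early end has to answer that.

And the early end? Z enters until 0.625 d. E reads 12% at 0.333 d and 10% at 0.833 d, each with a scatter of 2 percentage points, so the readings bracket the peak without giving its height. After the feed stops, Z has no further supply and reads 11% at 0.833 d, so I place the peak at or just after the end of the feed, somewhat above those readings.

How do the ends join? In my reckoning the highest E is the larger of this early peak and the stranded share, and in this flask the rule puts the stranded share at nil.

The forecast, holding that the “peak therefore falls at or just after feed end”, gives 17% at 0.64 d.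

The flask gives 17.6% at 0.652 d.

    G + E ⇌ Q (K = 100 L mol⁻¹, k = 0.590 L mol⁻¹ s⁻¹)
    2 L ⇌ X, settled at all times (K = 18000 L mol⁻¹)
    Z + L → L + E (k = 3.90 L mol⁻¹ s⁻¹)
    J + Q → G + D (k = 4.30 L mol⁻¹ s⁻¹)

With its margin of 0.200, this flask should keep 16.7% of its J charge, and 17% is there at 15.0 d, with D at 100%. The neighbour flask is charged with 0.720 equiv of J, the other charges and the time held, so its margin is −0.280 and the rule strands 28.0% as E. J is the limiting reagent in the neighbour flask, with 0% left at 15.0 d. D in the neighbour flask ends at 72.0%, E at 27.7%, and its best is 27.7%.

The numbers in the tables were computed for substances that don't exist, noise included.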